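**Plan**

1. Retrosynthetic cuts: first the C7 benzoate, then the C7 carbinol back to a ketone, then in one stroke the aryl–spiro bond C2–C1' and the C8–C8' bond. The last cut splits the seven-membered ring into a four-atom piece (C2, C1, C7, C8 of an ortho-bromoaryl ethyl ketone) and a three-atom piece (C1', C7', C8').
2. Enabling feature: the 2,6-dimethoxycyclohexadienone (ring B) is a dearomatised phenol whose spiro carbon C1' stands 1,3 to the methyl-bearing C8'. The unit C1'–C7'–C8' is therefore a latent spiro[2.5]octadienone (homo-quinone methide), electrophilic at C8' and, once opened, nucleophilic at the phenolate para carbon C1'. On ring A the C7 ketone makes C8 an enolate carbon and C2 carries bromine for palladium.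
3. Forward order: two three-step fragment syntheses, then a formal (4+3) annulation that makes C8–C8' and C2–C1' and with them the seven-membered ring and the spiro-dienone; ketone reduction and benzoylation finish.
4. Stereochemistry: C8' comes from (R)-propylene oxide through two inversions; C8 is set by base equilibration alpha to the ketone (trans to the C8' methyl); C7 by catalyst-controlled transfer hydrogenation. The spiro carbon is not a stereocentre because ring B is symmetric.

Key step: step 7

Remark on locants: lignan locants are used. C7/C8/C9 are the benzylic carbon, the adjacent methine and its methyl on the trimethoxyphenyl (ring A) side; C7'/C8'/C9' are the CH2, the methine and its methyl on the dienone (ring B) side; C1' is the spiro carbon and C2 the ring A carbon bonded to it. The target is (7R,8S,8'R), with the three substituents at C7, C8 and C8' alternately trans around the seven-membered ring.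

**Route**

Step 1
Reactants: 1 3,4,5-trimethoxybenzaldehyde
Product: 2 2-bromo-3,4,5-trimethoxybenzaldehyde
Conditions: NBS (1.05 equiv), MeCN, 23 °C
Reagents that add atoms: N-bromosuccinimide, O=C1CCC(=O)N1Br
Why: Electrophilic aromatic bromination; the two free ring positions are equivalent and each is activated by an ortho and a para methoxy group, so a single monobromide should form.

Step 2
Reactants: 2 2-bromo-3,4,5-trimethoxybenzaldehyde
Product: 3 rac-1-(2-bromo-3,4,5-trimethoxyphenyl)propan-1-ol
Conditions: EtMgBr, THF, −78 → 0 °C; aq. NH4Cl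
Reagents that add atoms: ethylmagnesium bromide, CC[Mg]Br
Why: Grignard addition to the aldehyde, which at low temperature should outrun bromine–magnesium exchange; the carbinol centre is racemic and is erased in step 3.

Step 3
Reactants: 3 rac-1-(2-bromo-3,4,5-trimethoxyphenyl)propan-1-ol
Product: 4 1-(2-bromo-3,4,5-trimethoxyphenyl)propan-1-one
Conditions: Dess–Martin periodinane, CH2Cl2, 23 °C
Reagents that add atoms: none
Why: Dess–Martin oxidation of the secondary benzylic alcohol to the aryl ethyl ketone under neutral conditions that leave the aryl bromide and the methyl ethers untouched.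

Step 4
Reactants: 5 4-bromo-2,6-dimethoxyphenol
Product: 6 (4-bromo-2,6-dimethoxyphenoxy)(tert-butyl)dimethylsilane
Conditions: TBSCl, imidazole, DMF, 23 °C
Reagents that add atoms: tert-butyldimethylsilyl chloride, CC(C)(C)[Si](C)(C)Cl
Why: Silylation of the phenol; it masks the acidic OH for the Grignard step and later serves as the fluoride-labile trigger of the key step.

Step 5
Reactants: 6 (4-bromo-2,6-dimethoxyphenoxy)(tert-butyl)dimethylsilane; 7 (R)-2-methyloxirane
Product: 9 (2R)-1-[4-(tert-butyldimethylsilyloxy)-3,5-dimethoxyphenyl]propan-2-ol, via aryl Grignard reagent 8 (not isolated)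
Conditions: Mg, THF, 50 °C; then CuI (10 mol %), 7, −30 → 0 °C; aq. NH4Cl
Reagents that add atoms: none
Why: Grignard formation followed by copper-catalysed SN2 opening of the epoxide at its unsubstituted carbon; the stereocentre of 7 is not touched, so the R carbinol should result.

Step 6
Reactants: 9 (2R)-1-[4-(tert-butyldimethylsilyloxy)-3,5-dimethoxyphenyl]propan-2-ol
Product: 10 (2R)-1-[4-(tert-butyldimethylsilyloxy)-3,5-dimethoxyphenyl]propan-2-yl 4-methylbenzenesulfonate
Conditions: TsCl, pyridine, DMAP (cat.), CH2Cl2, 0 → 23 °C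
Reagents that add atoms: p-toluenesulfonyl chloride, Cc1ccc(cc1)S(Cl)(=O)=O
Why: Sulfonylation at oxygen with retention at carbon; it turns the carbinol into the leaving group for aryl participation.

Step 7
Reactants: 4 1-(2-bromo-3,4,5-trimethoxyphenyl)propan-1-one; 10 (2R)-1-[4-(tert-butyldimethylsilyloxy)-3,5-dimethoxyphenyl]propan-2-yl 4-methylbenzenesulfonate
Product: 14 (7R,8S)-2,3,3',4,5'-pentamethoxy-7,8-dimethyl-7,8-dihydrospiro[benzo[7]annulene-5,1'-cyclohexa[2,5]diene]-4',9(6H)-dione, via lithium enolate 11 (not isolated), via spirocyclopropyl dienone 12 (not isolated), via ring-opened lithium phenolate 13 (not isolated)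
Conditions: 4, LiN(SiMe3)2, THF, −78 °C; then 10, CsF, 18-crown-6, −78 → 23 °C; then Pd2(dba)3 (5 mol %), tBuXPhos (12 mol %), 65 °C; then K2CO3, MeOH, 23 °C
Reagents that add atoms: none
Why: Proposed new method: a formal (4+3) annulation in which fluoride frees the phenolate of 10, whose para carbon displaces the tosylate (Ar1-3 participation, 3-exo-tet, inversion) to give homo-quinone methide 12; enolate 11 then opens 12 at its methyl-bearing carbon (second inversion, forming C8–C8' and rearomatising ring B to phenolate 13), after which zerovalent palladium inserts into the C–Br bond and C–C reductive elimination at the phenolate para carbon forms C2–C1'. The closest known reaction types are the homo-conjugate opening of spiro[2.5]octa-4,7-dien-6-ones and of doubly activated cyclopropanes by carbon nucleophiles, and the palladium-catalysed intramolecular arylative dearomatisation of para-substituted phenols; their union in one flask, the unstabilised ketone enolate and the seven-membered ring size are the untested parts. The one ring that persists, the seven-membered carbocycle, is closed by the aryl–spiro bond in a spiro mode (at the chain-bearing carbon para to the phenolate oxygen) through an eight-membered C,C-palladacycle, the cyclopropane being only a transient ring. C8' is fixed by the stereospecific double inversion, so the R carbinol centre of 10 maps onto 8'R with net retention, whereas C8 is formed unselectively but lies alpha to the ketone and is equilibrated by K2CO3/MeOH to the trans-7,8-dimethyl arrangement with both methyls pseudo-equatorial, the minor epimer being recyclable. The step needs opening of the cyclopropane at its more substituted carbon, which the cation-like transition state of an aromatisation-driven ring opening should secure (as with phenonium ions and spiro-activated cyclopropanes), and C-arylation at the para carbon instead of O- or alpha-arylation, which the substrate secures because the phenolate oxygen cannot reach palladium, alpha-arylation would give a four-membered ring, and the di-ortho-substituted arylpalladium couples slowly between molecules; the catalyst is added only once the enolate is consumed.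

Step 8
Reactants: 14 (7R,8S)-2,3,3',4,5'-pentamethoxy-7,8-dimethyl-7,8-dihydrospiro[benzo[7]annulene-5,1'-cyclohexa[2,5]diene]-4',9(6H)-dione
Product: 15 (7R,8S,9R)-9-hydroxy-2,3,3',4,5'-pentamethoxy-7,8-dimethyl-6,7,8,9-tetrahydrospiro[benzo[7]annulene-5,1'-cyclohexa[2,5]dien]-4'-one
Conditions: RuCl[(R,R)-TsDPEN](p-cymene) (2 mol %), HCO2H/Et3N (5:2), CH2Cl2, 25 °C
Reagents that add atoms: none
Why: Noyori–Ikariya asymmetric transfer hydrogenation; the (R,R) catalyst should deliver hydride to the aryl ketone face that gives the R carbinol (the sense known for aryl alkyl and benzo-fused cyclic ketones), trans to the C8 methyl, while its aryl-directed outer-sphere hydride transfer should spare the hindered cross-conjugated dienone carbonyl.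

Step 9
Reactants: 15 (7R,8S,9R)-9-hydroxy-2,3,3',4,5'-pentamethoxy-7,8-dimethyl-6,7,8,9-tetrahydrospiro[benzo[7]annulene-5,1'-cyclohexa[2,5]dien]-4'-one
Product: 16 CNP0201356.1, [(7R,8S,9R)-2,3,3',4,5'-pentamethoxy-7,8-dimethyl-4'-oxo-6,7,8,9-tetrahydrospiro[benzo[7]annulene-5,1'-cyclohexa[2,5]dien]-9-yl] benzoate
Conditions: BzCl, pyridine, DMAP (cat.), CH2Cl2, 0 → 23 °C
Reagents that add atoms: benzoyl chloride, O=C(Cl)c1ccccc1
Why: DMAP-catalysed acylation of the secondary alcohol at oxygen with retention at C7; the medium stays basic, so the dienone should not undergo dienone–phenol rearrangement.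

**Compound list**

1 | 3,4,5-trimethoxybenzaldehyde | COc1cc(C=O)cc(OC)c1OC | starting material
2 | 2-bromo-3,4,5-trimethoxybenzaldehyde | COc1cc(C=O)c(Br)c(OC)c1OC | intermediate
3 | rac-1-(2-bromo-3,4,5-trimethoxyphenyl)propan-1-ol | CCC(O)c1cc(OC)c(OC)c(OC)c1Br | intermediate
4 | 1-(2-bromo-3,4,5-trimethoxyphenyl)propan-1-one | CCC(=O)c1cc(OC)c(OC)c(OC)c1Br | intermediate
5 | 4-bromo-2,6-dimethoxyphenol | COc1cc(Br)cc(OC)c1O | starting material
6 | (4-bromo-2,6-dimethoxyphenoxy)(tert-butyl)dimethylsilane | COc1cc(Br)cc(OC)c1O[Si](C)(C)C(C)(C)C | intermediate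
7 | (R)-2-methyloxirane ((R)-propylene oxide) | C[C@@H]1CO1 | starting material
8 | [4-(tert-butyldimethylsilyloxy)-3,5-dimethoxyphenyl]magnesium bromide | COc1cc([Mg]Br)cc(OC)c1O[Si](C)(C)C(C)(C)C | intermediate
9 | (2R)-1-[4-(tert-butyldimethylsilyloxy)-3,5-dimethoxyphenyl]propan-2-ol | C[C@@H](O)Cc1cc(OC)c(O[Si](C)(C)C(C)(C)C)c(OC)c1 | intermediate
10 | (2R)-1-[4-(tert-butyldimethylsilyloxy)-3,5-dimethoxyphenyl]propan-2-yl 4-methylbenzenesulfonate | C[C@@H](OS(=O)(=O)c1ccc(C)cc1)Cc1cc(OC)c(O[Si](C)(C)C(C)(C)C)c(OC)c1 | intermediate
11 | lithium (Z)-1-(2-bromo-3,4,5-trimethoxyphenyl)prop-1-en-1-olate | C/C=C(\[O-])c1cc(OC)c(OC)c(OC)c1Br.[Li+] | intermediate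
12 | (1S)-5,7-dimethoxy-1-methylspiro[2.5]octa-4,7-dien-6-one | C[C@H]1CC12C=C(OC)C(=O)C(OC)=C2 | intermediate
13 | lithium 4-[(2R)-4-(2-bromo-3,4,5-trimethoxyphenyl)-2,3-dimethyl-4-oxobutyl]-2,6-dimethoxyphenolate (mixture at C3 of the butyl chain) | C[C@H](Cc1cc(OC)c([O-])c(OC)c1)C(C)C(=O)c1cc(OC)c(OC)c(OC)c1Br.[Li+] | intermediate
14 | (7R,8S)-2,3,3',4,5'-pentamethoxy-7,8-dimethyl-7,8-dihydrospiro[benzo[7]annulene-5,1'-cyclohexa[2,5]diene]-4',9(6H)-dione | COC1=CC2(C=C(OC)C1=O)C[C@@H](C)[C@H](C)C(=O)c1cc(OC)c(OC)c(OC)c12 | intermediate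
15 | (7R,8S,9R)-9-hydroxy-2,3,3',4,5'-pentamethoxy-7,8-dimethyl-6,7,8,9-tetrahydrospiro[benzo[7]annulene-5,1'-cyclohexa[2,5]dien]-4'-one | COC1=CC2(C=C(OC)C1=O)C[C@@H](C)[C@H](C)[C@@H](O)c1cc(OC)c(OC)c(OC)c12 | intermediate
16 | CNP0201356.1, [(7R,8S,9R)-2,3,3',4,5'-pentamethoxy-7,8-dimethyl-4'-oxo-6,7,8,9-tetrahydrospiro[benzo[7]annulene-5,1'-cyclohexa[2,5]dien]-9-yl] benzoate | COC1=CC2(C=C(OC)C1=O)C[C@@H](C)[C@H](C)[C@@H](OC(=O)c1ccccc1)c1cc(OC)c(OC)c(OC)c12 | target

**Count and risks**

Total steps: 9. Longest linear sequence: 6 steps (1–3, then 7–9; the branch 4–6, then 7–9, is equally long).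

Steps most likely to fail:

1. Step 7 (Proposed new method). What may go wrong: the events fall out of step. The unstabilised enolate may undergo O-alkylation or proton transfer, the transient cyclopropane may be opened at its CH2 carbon or by fluoride, or the spiro-closure of the seven-membered ring may be so slow that the arylpalladium is lost by protodebromination. The fallback makes the two bonds one at a time with known reaction types and a stabilised enolate; it sets out from aldehyde 2 and tosylate 10 and comes back at ketone 14. Roskamp homologation of 2 (methyl diazoacetate, SnCl2 cat., CH2Cl2) should give methyl 3-(2-bromo-3,4,5-trimethoxyphenyl)-3-oxopropanoate F1. Its potassium enolate (K2CO3, MeCN) should open cyclopropane 12, released from 10 with CsF and 18-crown-6, to give methyl (3R)-2-(2-bromo-3,4,5-trimethoxybenzoyl)-4-(4-hydroxy-3,5-dimethoxyphenyl)-3-methylbutanoate F2 as a mixture at C2. Palladium-catalysed arylative dearomatisation of the isolated phenol (Pd2(dba)3, tBuXPhos, K2CO3, 1,4-dioxane, 100 °C) should then close the ring to methyl (7R)-2,3,3',4,5'-pentamethoxy-7-methyl-4',9-dioxo-6,7,8,9-tetrahydrospiro[benzo[7]annulene-5,1'-cyclohexa[2,5]diene]-8-carboxylate F3. C-Methylation (MeI, K2CO3, acetone) gives methyl (7R)-2,3,3',4,5'-pentamethoxy-7,8-dimethyl-4',9-dioxo-6,7,8,9-tetrahydrospiro[benzo[7]annulene-5,1'-cyclohexa[2,5]diene]-8-carboxylate F4. Krapcho dealkoxycarbonylation (LiCl, wet DMSO, 130 °C) and the same K2CO3/MeOH equilibration return 14.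

2. Step 8. What may go wrong: poor facial selectivity from a catalyst–substrate mismatch, with hydride delivered anti to the C8 methyl so that the C7 epimer forms. The fallback sets out from ketone 14 and comes back at target 16. The matched catalyst RuCl[(S,S)-TsDPEN](p-cymene) is used on purpose to give the cis alcohol (7R,8S,9S)-9-hydroxy-2,3,3',4,5'-pentamethoxy-7,8-dimethyl-6,7,8,9-tetrahydrospiro[benzo[7]annulene-5,1'-cyclohexa[2,5]dien]-4'-one F5. The benzoate is then installed with inversion at C7 by a Mitsunobu reaction (PPh3, DIAD, PhCO2H, THF, 0 → 23 °C), which gives 16 directly and replaces both hydride control and the retentive acylation of step 9.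

3. Step 5. What may go wrong: halide opening of the epoxide to a halohydrin and incomplete Grignard formation from the hindered, electron-rich bromide. The fallback sets out from aryl bromide 6 and comes back at alcohol 9. Palladium-catalysed mono-alpha-arylation of acetone ([Pd(cinnamyl)Cl]2, Mor-DalPhos, Cs2CO3, acetone, 90 °C) should give 1-[4-(tert-butyldimethylsilyloxy)-3,5-dimethoxyphenyl]propan-2-one F6. An (R)-selective ketoreductase (NADPH-dependent alcohol dehydrogenase class; 2-propanol for cofactor recycling, pH 7 buffer, 30 °C) then reduces F6 to 9, so the stereocentre comes from the enzyme and not from the epoxide.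

Further compounds

F1 | step 7 | methyl 3-(2-bromo-3,4,5-trimethoxyphenyl)-3-oxopropanoate | COC(=O)CC(=O)c1cc(OC)c(OC)c(OC)c1Br
F2 | step 7 | methyl (3R)-2-(2-bromo-3,4,5-trimethoxybenzoyl)-4-(4-hydroxy-3,5-dimethoxyphenyl)-3-methylbutanoate | COC(=O)C(C(=O)c1cc(OC)c(OC)c(OC)c1Br)[C@H](C)Cc1cc(OC)c(O)c(OC)c1
F3 | step 7 | methyl (7R)-2,3,3',4,5'-pentamethoxy-7-methyl-4',9-dioxo-6,7,8,9-tetrahydrospiro[benzo[7]annulene-5,1'-cyclohexa[2,5]diene]-8-carboxylate | COC1=CC2(C=C(OC)C1=O)C[C@@H](C)C(C(=O)OC)C(=O)c1cc(OC)c(OC)c(OC)c12
F4 | step 7 | methyl (7R)-2,3,3',4,5'-pentamethoxy-7,8-dimethyl-4',9-dioxo-6,7,8,9-tetrahydrospiro[benzo[7]annulene-5,1'-cyclohexa[2,5]diene]-8-carboxylate | COC1=CC2(C=C(OC)C1=O)C[C@@H](C)C(C)(C(=O)OC)C(=O)c1cc(OC)c(OC)c(OC)c12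
F5 | step 8 | (7R,8S,9S)-9-hydroxy-2,3,3',4,5'-pentamethoxy-7,8-dimethyl-6,7,8,9-tetrahydrospiro[benzo[7]annulene-5,1'-cyclohexa[2,5]dien]-4'-one | COC1=CC2(C=C(OC)C1=O)C[C@@H](C)[C@H](C)[C@H](O)c1cc(OC)c(OC)c(OC)c12
F6 | step 5 | 1-[4-(tert-butyldimethylsilyloxy)-3,5-dimethoxyphenyl]propan-2-one | CC(=O)Cc1cc(OC)c(O[Si](C)(C)C(C)(C)C)c(OC)c1
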